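**Catalyst choice:** in step 7 whichever thiourea pseudoenantiomer gives the 2S flavanone is taken; the sign is checked on 13 by CD and chiral HPLC before scale-up.

## Retrosynthetic overview

1. Target 26 comes from ketone 23 by one-pot hydrogenolysis of four benzyl ethers and of the aryl ketone C=O.
2. 23 is cut at the diarylmethine carbon into flavan boronate 16 and chalcone 22; a Rh/(R)-BINAP asymmetric 1,4-addition joins them and sets the R centre.
3. 16 comes from (S)-6-bromoflavanone 13 (C4 deoxygenation, borylation); 13 comes from alkylidene β-ketoester 10 by enantioselective intramolecular oxa-Michael addition and decarboxylation.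
4. 10 comes from β-ketoester 4 (from methyl 2,4-dihydroxybenzoate) and aldehyde 8 (from 4-(benzyloxy)phenol); 22 comes from 2',4'-dihydroxyacetophenone and 4-(benzyloxy)benzaldehyde.
5. Ring order: all five benzene rings are bought; the only ring made is the pyran ring of the chroman (ring C), closed in step 7.

## Route

**Step 1**
Reactants: 1 methyl 2,4-dihydroxybenzoate
Product: 2 methyl 5-bromo-2,4-dihydroxybenzoate
Conditions: Br2 (1.0 equiv), AcOH, rt
Reagents that add atoms: bromine, BrBr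
Why: Electrophilic aromatic bromination goes to C5, which is para to the 2-OH and ortho to the 4-OH and less hindered than C3 between the two hydroxyls.

**Step 2**
Reactants: 2 methyl 5-bromo-2,4-dihydroxybenzoate
Product: 3 methyl 4-(benzyloxy)-5-bromo-2-hydroxybenzoate
Conditions: BnBr (1.05 equiv), K2CO3 (1.1 equiv), acetone, reflux
Reagents that add atoms: benzyl bromide, BrCc1ccccc1
Why: Williamson ether synthesis is selective for the free 4-OH because the 2-OH is held in a hydrogen bond to the ester carbonyl.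

**Step 3**
Reactants: 3 methyl 4-(benzyloxy)-5-bromo-2-hydroxybenzoate
Product: 4 tert-butyl 3-[4-(benzyloxy)-5-bromo-2-hydroxyphenyl]-3-oxopropanoate
Conditions: LiN(iPr)2 (3.5 equiv), t-BuOAc (3.6 equiv), THF, −78 °C; then 3, −78 → 0 °C; aq NH4Cl
Reagents that add atoms: tert-butyl acetate, CC(=O)OC(C)(C)C
Why: Crossed Claisen condensation in which excess lithium enolate deprotonates the phenol, acylates on the methyl ester and leaves the product as its enolate, while the tert-butyl ester blocks lactonisation to a 4-hydroxycoumarin.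

**Step 4**
Reactants: 5 4-(benzyloxy)phenol
Product: 7 5-(benzyloxy)-2-hydroxybenzaldehyde, via salicyl alcohol 6 (not isolated)
Conditions: MgCl2 (1.5 equiv), Et3N (3.8 equiv), (CH2O)n (6 equiv), MeCN, reflux; 1 M HCl work-up
Reagents that add atoms: paraformaldehyde (formaldehyde), C=O
Why: Casnati–Skattebøl ortho-formylation, in which the magnesium phenoxide directs formaldehyde to the carbon next to OH and the salicyl alcohol is oxidised by hydride transfer to a second formaldehyde.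

**Step 5**
Reactants: 7 5-(benzyloxy)-2-hydroxybenzaldehyde
Product: 8 5-(benzyloxy)-2-methoxybenzaldehyde
Conditions: MeI (1.5 equiv), K2CO3 (1.5 equiv), DMF, 40 °C
Reagents that add atoms: iodomethane, CI
Why: Williamson O-methylation of the only free phenol.

**Step 6**
Reactants: 4 tert-butyl 3-[4-(benzyloxy)-5-bromo-2-hydroxyphenyl]-3-oxopropanoate; 8 5-(benzyloxy)-2-methoxybenzaldehyde
Product: 10 tert-butyl 2-[4-(benzyloxy)-5-bromo-2-hydroxybenzoyl]-3-[5-(benzyloxy)-2-methoxyphenyl]prop-2-enoate (E/Z mixture), via aldol adduct 9 (not isolated)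
Conditions: piperidine (10 mol %), AcOH (10 mol %), 4 Å MS, toluene, rt
Reagents that add atoms: none
Why: Knoevenagel condensation of the doubly activated methylene with the aldehyde, kept mild so that the ketone-hydrogen-bonded phenol does not cyclise without stereocontrol.

**Step 7**
Reactants: 10 tert-butyl 2-[4-(benzyloxy)-5-bromo-2-hydroxybenzoyl]-3-[5-(benzyloxy)-2-methoxyphenyl]prop-2-enoate
Product: 13 (2S)-7-(benzyloxy)-2-[5-(benzyloxy)-2-methoxyphenyl]-6-bromochroman-4-one, via chromanone tert-butyl ester 11 (not isolated), via chromanone keto acid 12 (not isolated)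
Conditions: quinidine- or quinine-derived 9-epi-amino thiourea [N-aryl = 3,5-(CF3)2C6H3] (10 mol %, the pseudoenantiomer that delivers 2S), toluene, −25 °C; then TsOH·H2O (1 equiv), 80 °C; recrystallise (EtOH)
Reagents that add atoms: none
Why: 6-endo-trig intramolecular oxa-Michael addition in which the thiourea binds the β-ketoester and the quinuclidine nitrogen activates the phenol, so oxygen adds to one face of the alkylidene and sets C2 as S, after which acid cleaves the tert-butyl ester and the β-keto acid decarboxylates without touching C2.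

**Step 8**
Reactants: 13 (2S)-7-(benzyloxy)-2-[5-(benzyloxy)-2-methoxyphenyl]-6-bromochroman-4-one
Product: 14 (2S,4S)-7-(benzyloxy)-2-[5-(benzyloxy)-2-methoxyphenyl]-6-bromochroman-4-ol
Conditions: NaBH4 (1.5 equiv), THF/MeOH 1:1, 0 °C
Reagents that add atoms: none
Why: Hydride reduction of the aryl ketone gives mainly the 2,4-cis alcohol, and because C4 is removed in the next step its ratio does not matter while C2 is not enolisable and stays S.

**Step 9**
Reactants: 14 (2S,4S)-7-(benzyloxy)-2-[5-(benzyloxy)-2-methoxyphenyl]-6-bromochroman-4-ol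
Product: 15 (2S)-7-(benzyloxy)-2-[5-(benzyloxy)-2-methoxyphenyl]-6-bromochromane
Conditions: Et3SiH (3 equiv), TFA (10 equiv), CH2Cl2, 0 °C, 30 min
Reagents that add atoms: none
Why: Ionic hydrogenation, in which the C4 cation stabilised by the para benzyloxy group and the ring oxygen is trapped by silane hydride faster than the C2–O bond can ionise.

**Step 10**
Reactants: 15 (2S)-7-(benzyloxy)-2-[5-(benzyloxy)-2-methoxyphenyl]-6-bromochromane
Product: 16 2-{(2S)-7-(benzyloxy)-2-[5-(benzyloxy)-2-methoxyphenyl]chroman-6-yl}-4,4,5,5-tetramethyl-1,3,2-dioxaborolane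
Conditions: B2pin2 (1.5 equiv), PdCl2(dppf) (5 mol %), KOAc (3 equiv), 1,4-dioxane, 90 °C
Reagents that add atoms: bis(pinacolato)diboron, CC1(C)OB(OC1(C)C)B1OC(C)(C)C(C)(C)O1
Why: Miyaura borylation of the aryl bromide under weakly basic conditions that leave the benzyl ethers and the C2 centre alone.

**Step 11**
Reactants: 17 1-(2,4-dihydroxyphenyl)ethanone
Product: 18 1-[4-(benzyloxy)-2-hydroxyphenyl]ethanone
Conditions: BnBr (1.05 equiv), K2CO3 (1.1 equiv), acetone, reflux
Reagents that add atoms: benzyl bromide, BrCc1ccccc1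
Why: Williamson ether synthesis at the free 4-OH, the 2-OH being chelated to the ketone.

**Step 12**
Reactants: 18 1-[4-(benzyloxy)-2-hydroxyphenyl]ethanone
Product: 19 1-[4-(benzyloxy)-2-methoxyphenyl]ethanone
Conditions: MeI (2 equiv), K2CO3 (2 equiv), DMF, 50 °C
Reagents that add atoms: iodomethane, CI
Why: Williamson O-methylation of the chelated phenol under slightly forcing conditions.

**Step 13**
Reactants: 19 1-[4-(benzyloxy)-2-methoxyphenyl]ethanone; 20 4-(benzyloxy)benzaldehyde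
Product: 22 (E)-1-[4-(benzyloxy)-2-methoxyphenyl]-3-[4-(benzyloxy)phenyl]prop-2-en-1-one, via aldol adduct 21 (not isolated)
Conditions: KOH (aq 50%), EtOH, rt
Reagents that add atoms: none
Why: Claisen–Schmidt condensation with E1cB dehydration to the conjugated E enone, which crystallises from the medium.

**Step 14**
Reactants: 16 2-{(2S)-7-(benzyloxy)-2-[5-(benzyloxy)-2-methoxyphenyl]chroman-6-yl}-4,4,5,5-tetramethyl-1,3,2-dioxaborolane; 22 (E)-1-[4-(benzyloxy)-2-methoxyphenyl]-3-[4-(benzyloxy)phenyl]prop-2-en-1-one (2 equiv)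
Product: 23 (3R)-1-[4-(benzyloxy)-2-methoxyphenyl]-3-[4-(benzyloxy)phenyl]-3-{(2S)-7-(benzyloxy)-2-[5-(benzyloxy)-2-methoxyphenyl]chroman-6-yl}propan-1-one
Conditions: [RhCl(C2H4)2]2 (2.5 mol %), (R)-BINAP (6 mol %), KOH (0.5 equiv), 1,4-dioxane/H2O 10:1, 60 °C
Reagents that add atoms: none
Why: Hayashi–Miyaura asymmetric conjugate addition in which the aryl–rhodium/(R)-BINAP species inserts the E enone on its α-re face, giving the R diarylmethine centre under catalyst control while the remote C2 centre is untouched.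

**Step 15**
Reactants: 23 (3R)-1-[4-(benzyloxy)-2-methoxyphenyl]-3-[4-(benzyloxy)phenyl]-3-{(2S)-7-(benzyloxy)-2-[5-(benzyloxy)-2-methoxyphenyl]chroman-6-yl}propan-1-one
Product: 26 (2S)-2-(5-hydroxy-2-methoxyphenyl)-6-[(1R)-3-(4-hydroxy-2-methoxyphenyl)-1-(4-hydroxyphenyl)propyl]chroman-7-ol, via tetraphenol ketone 24 (not isolated), via tetraphenol carbinol 25 (not isolated)
Conditions: H2 (4 bar), 10% Pd/C, EtOAc/MeOH 1:1, HCl (0.2 equiv), rt → 40 °C
Reagents that add atoms: none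
Why: Catalytic hydrogenolysis removes the four benzyl ethers, and the electron-rich aryl ketone is then reduced through its carbinol to CH2 under acid, while the cyclic C2–O ether and both stereocentres, which bear no exchangeable hydrogen, survive.

## Compound list

1 | methyl 2,4-dihydroxybenzoate | COC(=O)c1ccc(O)cc1O | starting material
2 | methyl 5-bromo-2,4-dihydroxybenzoate | COC(=O)c1cc(Br)c(O)cc1O | intermediate
3 | methyl 4-(benzyloxy)-5-bromo-2-hydroxybenzoate | COC(=O)c1cc(Br)c(OCc2ccccc2)cc1O | intermediate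
4 | tert-butyl 3-[4-(benzyloxy)-5-bromo-2-hydroxyphenyl]-3-oxopropanoate | CC(C)(C)OC(=O)CC(=O)c1cc(Br)c(OCc2ccccc2)cc1O | intermediate
5 | 4-(benzyloxy)phenol | Oc1ccc(OCc2ccccc2)cc1 | starting material
6 | 4-(benzyloxy)-2-(hydroxymethyl)phenol (salicyl alcohol, not isolated) | OCc1cc(OCc2ccccc2)ccc1O | intermediate
7 | 5-(benzyloxy)-2-hydroxybenzaldehyde | O=Cc1cc(OCc2ccccc2)ccc1O | intermediate
8 | 5-(benzyloxy)-2-methoxybenzaldehyde | COc1ccc(OCc2ccccc2)cc1C=O | intermediate
9 | tert-butyl 2-[4-(benzyloxy)-5-bromo-2-hydroxybenzoyl]-3-[5-(benzyloxy)-2-methoxyphenyl]-3-hydroxypropanoate (aldol adduct, diastereomer mixture, not isolated) | COc1ccc(OCc2ccccc2)cc1C(O)C(C(=O)OC(C)(C)C)C(=O)c1cc(Br)c(OCc2ccccc2)cc1O | intermediate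
10 | tert-butyl 2-[4-(benzyloxy)-5-bromo-2-hydroxybenzoyl]-3-[5-(benzyloxy)-2-methoxyphenyl]prop-2-enoate (E/Z mixture, geometry not fixed) | COc1ccc(OCc2ccccc2)cc1C=C(C(=O)OC(C)(C)C)C(=O)c1cc(Br)c(OCc2ccccc2)cc1O | intermediate
11 | tert-butyl (2S)-7-(benzyloxy)-2-[5-(benzyloxy)-2-methoxyphenyl]-6-bromo-4-oxochromane-3-carboxylate (C3 epimerisable, not isolated) | COc1ccc(OCc2ccccc2)cc1[C@@H]1C(C(=O)OC(C)(C)C)C(=O)c2cc(Br)c(OCc3ccccc3)cc2O1 | intermediate
12 | (2S)-7-(benzyloxy)-2-[5-(benzyloxy)-2-methoxyphenyl]-6-bromo-4-oxochromane-3-carboxylic acid (C3 epimerisable, not isolated) | COc1ccc(OCc2ccccc2)cc1[C@@H]1C(C(=O)O)C(=O)c2cc(Br)c(OCc3ccccc3)cc2O1 | intermediate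
13 | (2S)-7-(benzyloxy)-2-[5-(benzyloxy)-2-methoxyphenyl]-6-bromochroman-4-one | COc1ccc(OCc2ccccc2)cc1[C@@H]1CC(=O)c2cc(Br)c(OCc3ccccc3)cc2O1 | intermediate
14 | (2S,4S)-7-(benzyloxy)-2-[5-(benzyloxy)-2-methoxyphenyl]-6-bromochroman-4-ol | COc1ccc(OCc2ccccc2)cc1[C@@H]1C[C@H](O)c2cc(Br)c(OCc3ccccc3)cc2O1 | intermediate
15 | (2S)-7-(benzyloxy)-2-[5-(benzyloxy)-2-methoxyphenyl]-6-bromochromane | COc1ccc(OCc2ccccc2)cc1[C@@H]1CCc2cc(Br)c(OCc3ccccc3)cc2O1 | intermediate
16 | 2-{(2S)-7-(benzyloxy)-2-[5-(benzyloxy)-2-methoxyphenyl]chroman-6-yl}-4,4,5,5-tetramethyl-1,3,2-dioxaborolane | COc1ccc(OCc2ccccc2)cc1[C@@H]1CCc2cc(B3OC(C)(C)C(C)(C)O3)c(OCc3ccccc3)cc2O1 | intermediate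
17 | 1-(2,4-dihydroxyphenyl)ethanone | CC(=O)c1ccc(O)cc1O | starting material
18 | 1-[4-(benzyloxy)-2-hydroxyphenyl]ethanone | CC(=O)c1ccc(OCc2ccccc2)cc1O | intermediate
19 | 1-[4-(benzyloxy)-2-methoxyphenyl]ethanone | COc1cc(OCc2ccccc2)ccc1C(C)=O | intermediate
20 | 4-(benzyloxy)benzaldehyde | O=Cc1ccc(OCc2ccccc2)cc1 | starting material
21 | 1-[4-(benzyloxy)-2-methoxyphenyl]-3-[4-(benzyloxy)phenyl]-3-hydroxypropan-1-one (racemic aldol adduct, not isolated) | COc1cc(OCc2ccccc2)ccc1C(=O)CC(O)c1ccc(OCc2ccccc2)cc1 | intermediate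
22 | (E)-1-[4-(benzyloxy)-2-methoxyphenyl]-3-[4-(benzyloxy)phenyl]prop-2-en-1-one | COc1cc(OCc2ccccc2)ccc1C(=O)/C=C/c1ccc(OCc2ccccc2)cc1 | intermediate
23 | (3R)-1-[4-(benzyloxy)-2-methoxyphenyl]-3-[4-(benzyloxy)phenyl]-3-{(2S)-7-(benzyloxy)-2-[5-(benzyloxy)-2-methoxyphenyl]chroman-6-yl}propan-1-one | COc1cc(OCc2ccccc2)ccc1C(=O)C[C@H](c1ccc(OCc2ccccc2)cc1)c1cc2c(cc1OCc1ccccc1)O[C@H](c1cc(OCc3ccccc3)ccc1OC)CC2 | intermediate
24 | (3R)-1-(4-hydroxy-2-methoxyphenyl)-3-(4-hydroxyphenyl)-3-[(2S)-7-hydroxy-2-(5-hydroxy-2-methoxyphenyl)chroman-6-yl]propan-1-one (not isolated) | COc1cc(O)ccc1C(=O)C[C@H](c1ccc(O)cc1)c1cc2c(cc1O)O[C@H](c1cc(O)ccc1OC)CC2 | intermediate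
25 | (2S)-6-[(1R)-3-hydroxy-3-(4-hydroxy-2-methoxyphenyl)-1-(4-hydroxyphenyl)propyl]-2-(5-hydroxy-2-methoxyphenyl)chroman-7-ol (carbinol epimers, not isolated) | COc1cc(O)ccc1C(O)C[C@H](c1ccc(O)cc1)c1cc2c(cc1O)O[C@H](c1cc(O)ccc1OC)CC2 | intermediate
26 | (2S)-2-(5-hydroxy-2-methoxyphenyl)-6-[(1R)-3-(4-hydroxy-2-methoxyphenyl)-1-(4-hydroxyphenyl)propyl]chroman-7-ol | COc1cc(O)ccc1CC[C@H](c1ccc(O)cc1)c1cc2c(cc1O)O[C@H](c1cc(O)ccc1OC)CC2 | target

## Step count and risks

Total step count: 15. Longest linear sequence: 10 steps (1 → 2 → 3 → 4 → 10 → 13 → 14 → 15 → 16 → 23 → 26, that is steps 1, 2, 3, 6, 7, 8, 9, 10, 14, 15), which is two thirds of the total.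

**Step 7 (enantioselective oxa-Michael/decarboxylation).** The ortho-methoxy aryl group or the bromophenol may lower the ee. The fallback sets out from 10 and closes the ring without stereocontrol, then resolves. DABCO (10 mol %) in toluene at rt gives racemic chromanone tert-butyl ester F1; TsOH·H2O at 80 °C in the same pot takes it through racemic keto acid F2 to racemic flavanone F3. Asymmetric transfer hydrogenation with kinetic resolution follows: RuCl(p-cymene)[(S,S)-TsDPEN] (1 mol %), HCO2H/Et3N 5:2, EtOAc, rt, stopped near 50% conversion. The 2S enantiomer is reduced to the cis alcohol, while the slow-reacting (2R)-flavanone F4 is left and removed by chromatography. The fallback comes back to the route at 14.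

**Step 14 (Rh-catalysed addition of the hindered, electron-rich ortho-benzyloxy boronate).** Protodeboronation or slow transmetalation may win. The fallback sets out from 15 and exchanges the roles of the two aryl groups. n-BuLi in THF at −78 °C gives aryllithium F5, and DMF converts it to (2S)-7-(benzyloxy)-2-[5-(benzyloxy)-2-methoxyphenyl]chromane-6-carbaldehyde F6. Claisen–Schmidt condensation of F6 with ketone 19 (KOH, EtOH/THF, rt) passes through aldol adduct F7 to the flavanyl enone F8. Addition of commercial 4-(benzyloxy)phenylboronic acid (OB(O)c1ccc(OCc2ccccc2)cc1, 3 equiv) follows with [RhCl(C2H4)2]2/(S)-BINAP, KOH, dioxane/H2O, 60 °C. Because the incoming and resident aryl groups are swapped, the opposite ligand enantiomer gives the same R centre. The fallback comes back to the route at 23.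

**Step 15 (one-pot debenzylation and ketone deoxygenation).** The reaction may stall at ketone 24 or carbinol 25, or the acid may start to open the C2–O bond. The fallback sets out from 23 and removes the carbonyl without acid before a neutral hydrogenolysis. TsNHNH2 in EtOH with catalytic AcOH at reflux gives tosylhydrazone F9. Catecholborane in CHCl3 at 0 °C, then NaOAc·3H2O at reflux, gives the methylene compound F10, the tetra-O-benzyl ether of the target. H2 (1 atm) over Pd(OH)2 on carbon in EtOAc/MeOH at rt then cleaves the benzyl ethers. The fallback comes back to the route at 26.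

## Further compounds

F1 | step 7 | racemic tert-butyl 7-(benzyloxy)-2-[5-(benzyloxy)-2-methoxyphenyl]-6-bromo-4-oxochromane-3-carboxylate | COc1ccc(OCc2ccccc2)cc1C1Oc2cc(OCc3ccccc3)c(Br)cc2C(=O)C1C(=O)OC(C)(C)C
F2 | step 7 | racemic 7-(benzyloxy)-2-[5-(benzyloxy)-2-methoxyphenyl]-6-bromo-4-oxochromane-3-carboxylic acid | COc1ccc(OCc2ccccc2)cc1C1Oc2cc(OCc3ccccc3)c(Br)cc2C(=O)C1C(O)=O
F3 | step 7 | racemic 7-(benzyloxy)-2-[5-(benzyloxy)-2-methoxyphenyl]-6-bromochroman-4-one | COc1ccc(OCc2ccccc2)cc1C1CC(=O)c2cc(Br)c(OCc3ccccc3)cc2O1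
F4 | step 7 | (2R)-7-(benzyloxy)-2-[5-(benzyloxy)-2-methoxyphenyl]-6-bromochroman-4-one | COc1ccc(OCc2ccccc2)cc1[C@H]1CC(=O)c2cc(Br)c(OCc3ccccc3)cc2O1
F5 | step 14 | {(2S)-7-(benzyloxy)-2-[5-(benzyloxy)-2-methoxyphenyl]chroman-6-yl}lithium | COc1ccc(OCc2ccccc2)cc1[C@@H]1CCc2cc([Li])c(OCc3ccccc3)cc2O1
F6 | step 14 | (2S)-7-(benzyloxy)-2-[5-(benzyloxy)-2-methoxyphenyl]chromane-6-carbaldehyde | COc1ccc(OCc2ccccc2)cc1[C@@H]1CCc2cc(C=O)c(OCc3ccccc3)cc2O1
F7 | step 14 | 1-[4-(benzyloxy)-2-methoxyphenyl]-3-{(2S)-7-(benzyloxy)-2-[5-(benzyloxy)-2-methoxyphenyl]chroman-6-yl}-3-hydroxypropan-1-one (carbinol epimers) | COc1ccc(OCc2ccccc2)cc1[C@@H]1CCc2cc(C(O)CC(=O)c3ccc(OCc4ccccc4)cc3OC)c(OCc3ccccc3)cc2O1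
F8 | step 14 | (E)-1-[4-(benzyloxy)-2-methoxyphenyl]-3-{(2S)-7-(benzyloxy)-2-[5-(benzyloxy)-2-methoxyphenyl]chroman-6-yl}prop-2-en-1-one | COc1ccc(OCc2ccccc2)cc1[C@@H]1CCc2cc(/C=C/C(=O)c3ccc(OCc4ccccc4)cc3OC)c(OCc3ccccc3)cc2O1
F9 | step 15 | 4-methylbenzenesulfonohydrazone of ketone 23 | COc1cc(OCc2ccccc2)ccc1C(=NNS(=O)(=O)c1ccc(C)cc1)C[C@H](c1ccc(OCc2ccccc2)cc1)c1cc2c(cc1OCc1ccccc1)O[C@H](c1cc(OCc3ccccc3)ccc1OC)CC2
F10 | step 15 | (2S)-7-(benzyloxy)-2-[5-(benzyloxy)-2-methoxyphenyl]-6-{(1R)-3-[4-(benzyloxy)-2-methoxyphenyl]-1-[4-(benzyloxy)phenyl]propyl}chromane | COc1cc(OCc2ccccc2)ccc1CC[C@H](c1ccc(OCc2ccccc2)cc1)c1cc2c(cc1OCc1ccccc1)O[C@H](c1cc(OCc3ccccc3)ccc1OC)CC2
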